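**Retrosynthesis**
1. The target comes from the fully silylated tetracycle **16**: C6 aldehyde by TEMPO oxidation, C19 acetate by acetylation, C15 enone by SeO2/DMP.
2. Rings C/D (bicyclo[3.2.1]octane, C8 quaternary) come from Pd(II)-mediated oxidative cyclization of the lactone silyl ketene acetal onto the axial C13 isopropenyl group. This is the last ring formed.
3. Ring B (spiro δ-lactone) and the C9–C10 bond come from Ti(III) reductive opening of the A-ring spiro-epoxide **7**, Giese addition to the cyclohexene ester **14**, and in situ lactonization.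
4. Ring A is built from 3-methylcyclohexenone: Cu-catalysed conjugate addition sets C4, with vinyl as the latent C19, and a Mukaiyama aldol sets C6. Ring C is built from 3-methoxybenzoic acid: Birch reduction, Rh-catalysed conjugate addition sets C13, CBS reduction sets C11.
5. Ring order: A and C (from starting materials), then B, then D.

Numbering is ent-kaurane numbering (C1–C20). Assumption: catalyst and ligand enantiomers in Steps 1, 9 and 11 are chosen to give the configurations drawn, and C8 of **11** and **15** is epimerizable and left undefined.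

---

### Fragment A (A-ring spiro-epoxide)

**Step 1**
Reactants: **1** 3-methylcyclohex-2-en-1-one
Product: **2** (3-ethenyl-3-methylcyclohex-1-en-1-yl)oxy-trimethylsilane (C4 quaternary centre set)
Conditions: CH2=CHMgBr, CuBr·SMe2 (5 mol %), chiral ferrocenyl diphosphine (Josiphos-type, 6 mol %), MTBE, −78 °C; then TMSCl, −78→0 °C
Reagents that add atoms: vinylmagnesium bromide `C=C[Mg]Br`; chlorotrimethylsilane `C[Si](C)(C)Cl`
Why: Cu-catalysed asymmetric conjugate addition to a β,β-disubstituted enone creates the C4 quaternary centre, with vinyl as the latent C19. The enolate forms only toward C5, so TMSCl traps it as a regiodefined silyl enol ether.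

**Step 2**
Reactants: **2**, formaldehyde
Product: **3** 2-(hydroxymethyl)-3-methyl-3-vinylcyclohexan-1-one (CH2OH cis to vinyl)
Conditions: 37% aq. HCHO, Sc(OTf)3 (10 mol %), THF/H2O 9:1, 0 °C
Reagents that add atoms: formaldehyde `C=O`
Why: Mukaiyama aldol with aqueous formaldehyde installs C6 at C5. C5 is α to the ketone and epimerizable, so the epimer with C6 cis to C19 (as in the target) is isolated and the other is recycled with DBU.

**Step 3**
Reactants: **3**
Product: **4** the TBS ether of **3**
Conditions: TBSCl, imidazole, DMF, rt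
Reagents that add atoms: tert-butyldimethylsilyl chloride `CC(C)(C)[Si](C)(C)Cl`
Why: Silylation blocks the β-hydroxy ketone against retro-aldol and elimination, and no stereocentre is touched.

**Step 4**
Reactants: **4**
Product: **5** 4-[(TBSO)methyl]-5-ethenyl-5-methyl-1-oxaspiro[2.5]octane
Conditions: Me3S⁺I⁻, n-BuLi, THF, −10 °C
Reagents that add atoms: trimethylsulfonium iodide `C[S+](C)C.[I-]` (transfers CH2 = C20)
Why: Corey–Chaykovsky epoxidation of the C10 ketone builds the radical precursor. The epoxide configuration is irrelevant because Ti(III) opening converges on the planar C10 radical.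

**Step 5**
Reactants: **5**
Product: **6** [4-(TBSO-methyl)-5-methyl-1-oxaspiro[2.5]octan-5-yl]methanol (C19–OH)
Conditions: O3, CH2Cl2/MeOH, −78 °C; then NaBH4, 0 °C
Reagents that add atoms: ozone `[O-][O+]=O`
Why: Ozonolysis cleaves only the monosubstituted alkene, leaving the epoxide and silyl ether, and NaBH4 reduces the resulting C19 aldehyde. C4 is quaternary, so its configuration is retained.

**Step 6**
Reactants: **6**
Product: **7** TES ether of **6** (fragment A)
Conditions: TESCl, imidazole, DMF, rt
Reagents that add atoms: chlorotriethylsilane `CC[Si](Cl)(CC)CC`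
Why: TES is a primary silyl group that can later be removed selectively in the presence of the TBS groups.

### Fragment C (ring-C acceptor)

**Step 7**
Reactants: **8** 3-methoxybenzoic acid
Product: **9** 3-oxocyclohex-4-ene-1-carboxylic acid (racemic at C8)
Conditions: Li, NH3(l), EtOH, THF, −78 °C; then 2 M HCl, rt
Reagents that add atoms: water `O` (enol-ether hydrolysis)
Why: Birch reduction gives the 1,4-diene, and acid hydrolysis of the enol ether with isomerization gives the conjugated γ-carboxy enone. C8 becomes sp2 later, so its configuration is irrelevant.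

**Step 8**
Reactants: **9**
Product: **10** methyl ester
Conditions: MeI, K2CO3, DMF, rt
Reagents that add atoms: iodomethane `CI`
Why: Simple O-alkylation of the carboxylate.

**Step 9**
Reactants: **10**, isopropenylboronic acid pinacol ester
Product: **11** methyl 3-oxo-5-(prop-1-en-2-yl)cyclohexane-1-carboxylate (C13 set; C8 epimers)
Conditions: [Rh(cod)Cl]2 (2.5 mol %), (S)-BINAP (6 mol %), aq. KOH, dioxane, 50 °C
Reagents that add atoms: isopropenylBpin `CC(=C)B1OC(C)(C)C(C)(C)O1`
Why: Hayashi-type Rh-catalysed asymmetric 1,4-addition to the enone β-carbon sets C13 by catalyst control. C8 epimers converge at the next step.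

**Step 10**
Reactants: **11**
Product: **12** methyl 3-oxo-5-(prop-1-en-2-yl)cyclohex-1-ene-1-carboxylate
Conditions: IBX (1.5 equiv), DMSO, 65 °C
Reagents that add atoms: none
Why: Nicolaou dehydrogenation forms the ester-conjugated C8=C9 enone and destroys the C8 stereocentre.

**Step 11**
Reactants: **12**
Product: **13** methyl 3-hydroxy-5-(prop-1-en-2-yl)cyclohex-1-ene-1-carboxylate (OH trans to isopropenyl)
Conditions: (S)-Me-CBS (10 mol %), BH3·SMe2, THF, −20 °C
Reagents that add atoms: none (BH3 supplies only H)
Why: CBS reduction is catalyst-controlled and sets C11 with OH trans to C13. Trans is required so that C11–O and C10 end up diequatorial in the final bicycle.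

**Step 12**
Reactants: **13**
Product: **14** TBS ether (acceptor)
Conditions: TBSCl, imidazole, DMF, rt
Reagents that add atoms: `CC(C)(C)[Si](C)(C)Cl`
Why: Protection prevents the free OH from interfering in the Ti(III) step.

### Assembly

**Step 13**
Reactants: **7**, **14**
Product: **15** spiro-δ-lactone (C9–C10 bond; C20–O–C7 lactone)
Conditions: Cp2TiCl2 (2.2 equiv), Zn dust, 2,4,6-collidine·HCl, THF, rt
Reagents that add atoms: none (collidinium supplies only H; MeOH is lost)
Why: Ti(III) opens the epoxide to the tertiary C10 radical with Ti–O–C20, which adds to C9 of the enoate (Giese) anti to the pseudoaxial C11–OTBS. The radical approaches from the ring-A face remote from axial C19, so C20 ends up syn-diaxial to C19 and C9 equatorial. The Ti enolate is protonated at C8 and the alkoxide lactonizes onto the methyl ester.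

**Step 14**
Reactants: **15**
Product: **16** bicyclo[3.2.1]octane lactone
Conditions: (i) LDA, TMSCl, THF, −78 °C; (ii) Pd(OAc)2 (20 mol %), benzoquinone, MeCN, 40 °C
Reagents that add atoms: none (the TMS group is lost)
Why: The silyl ketene acetal carbon C8 attacks the terminal CH2= of the axial C13 isopropenyl (Pd(II) carbopalladation), and β-H elimination gives the exocyclic C16=C17 alkene. Ring D can only close on the face syn to C13, so C15 is axial and C7 equatorial at C8.

**Step 15**
Reactants: **16**
Product: **17** C15 allylic alcohol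
Conditions: SeO2 (1.5 equiv), TBHP (3 equiv), CH2Cl2, rt
Reagents that add atoms: selenium dioxide `O=[Se]=O` (source of the new OH); co-oxidant TBHP `CC(C)(C)OO`
Why: Riley oxidation occurs only at C15, the single allylic CH2 (C13 is a bridgehead), as in ent-kaurene chemistry. The C15 configuration is destroyed in the next step.

**Step 16**
Reactants: **17**
Product: **18** C15 ketone (enone)
Conditions: Dess–Martin periodinane, NaHCO3, CH2Cl2, rt
Reagents that add atoms: none
Why: The only free OH is oxidized to the conjugated exo-methylene ketone, and the silyl ethers are inert.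

**Step 17**
Reactants: **18**
Product: **19** C19 alcohol
Conditions: PPTS (0.2 equiv), MeOH/CH2Cl2 1:1, 0 °C
Reagents that add atoms: none (H only)
Why: Primary TES ether is cleaved selectively over the two TBS ethers.

**Step 18**
Reactants: **19**
Product: **20** C19 acetate
Conditions: Ac2O, Et3N, DMAP, CH2Cl2, rt
Reagents that add atoms: acetic anhydride `CC(=O)OC(C)=O`
Why: Acylation of the axial primary alcohol gives the required 19-OAc, and the enone, lactone and TBS ethers are untouched.

**Step 19**
Reactants: **20**
Product: **21** 6,11-diol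
Conditions: HF·pyridine, THF/pyridine, rt
Reagents that add atoms: none (H only)
Why: Both TBS ethers are removed, and the acetate, lactone and enone tolerate buffered HF.

**Step 20**
Reactants: **21**
Product: **22** target
Conditions: TEMPO (10 mol %), PhI(OAc)2 (1.2 equiv), CH2Cl2, rt
Reagents that add atoms: none
Why: TEMPO/BAIB oxidizes only the primary C6–OH to the aldehyde, leaving the hindered secondary C11–OH and the acetate unchanged. The mild, neutral conditions do not epimerize C5.

---

### Compound list
| # | Name | SMILES | Role |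
|---|---|---|---|
| 1 | 3-methylcyclohex-2-en-1-one | `CC1=CC(=O)CCC1` | starting material |
| 2 | 3-ethenyl-3-methylcyclohex-1-enyl TMS ether | `C=C[C@]1(C)CCCC(O[Si](C)(C)C)=C1` | intermediate |
| 3 | 2-(hydroxymethyl)-3-methyl-3-vinylcyclohexanone | `O=C1CCC[C@@](C)(C=C)[C@H]1CO` | intermediate |
| 4 | TBS ether of 3 | `O=C1CCC[C@@](C)(C=C)[C@H]1CO[Si](C)(C)C(C)(C)C` | intermediate |
| 5 | spiro-epoxide with vinyl | `C12(CO2)CCC[C@@](C)(C=C)[C@H]1CO[Si](C)(C)C(C)(C)C` | intermediate |
| 6 | spiro-epoxide, C19 alcohol | `C12(CO2)CCC[C@@](C)(CO)[C@H]1CO[Si](C)(C)C(C)(C)C` | intermediate |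
| 7 | spiro-epoxide, C19 TES ether (fragment A) | `C12(CO2)CCC[C@@](C)(CO[Si](CC)(CC)CC)[C@H]1CO[Si](C)(C)C(C)(C)C` | intermediate |
| 8 | 3-methoxybenzoic acid | `COC1=CC=CC(=C1)C(=O)O` | starting material |
| 9 | 3-oxocyclohex-4-ene-1-carboxylic acid | `OC(=O)C1CC(=O)C=CC1` | intermediate |
| 10 | methyl 3-oxocyclohex-4-ene-1-carboxylate | `COC(=O)C1CC(=O)C=CC1` | intermediate |
| 11 | methyl 3-oxo-5-isopropenylcyclohexane-1-carboxylate | `COC(=O)C1CC(=O)C[C@@H](C(C)=C)C1` | intermediate |
| 12 | methyl 3-oxo-5-isopropenylcyclohex-1-ene-1-carboxylate | `COC(=O)C1=CC(=O)C[C@@H](C(C)=C)C1` | intermediate |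
| 13 | methyl 3-hydroxy-5-isopropenylcyclohex-1-ene-1-carboxylate | `COC(=O)C1=C[C@H](O)C[C@@H](C(C)=C)C1` | intermediate |
| 14 | TBS ether of 13 (acceptor) | `COC(=O)C1=C[C@H](O[Si](C)(C)C(C)(C)C)C[C@@H](C(C)=C)C1` | intermediate |
| 15 | spiro-lactone: 6-OTBS, 11-OTBS, 19-OTES, C13 isopropenyl | `C=C(C)[C@@H]1C[C@@H](O[Si](C)(C)C(C)(C)C)[C@@H]2[C@@]3(CCC[C@@](C)(CO[Si](CC)(CC)CC)[C@H]3CO[Si](C)(C)C(C)(C)C)COC(=O)C2C1` | intermediate |
| 16 | bicyclo[3.2.1]octane lactone, C15 H2 | `C=C1C[C@]23C[C@H]1C[C@@H](O[Si](C)(C)C(C)(C)C)[C@@H]2[C@@]1(CCC[C@@](C)(CO[Si](CC)(CC)CC)[C@H]1CO[Si](C)(C)C(C)(C)C)COC3=O` | intermediate |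
| 17 | C15 allylic alcohol (epimers) | `C=C1C(O)[C@]23C[C@H]1C[C@@H](O[Si](C)(C)C(C)(C)C)[C@@H]2[C@@]1(CCC[C@@](C)(CO[Si](CC)(CC)CC)[C@H]1CO[Si](C)(C)C(C)(C)C)COC3=O` | intermediate |
| 18 | C15 enone | `C=C1C(=O)[C@]23C[C@H]1C[C@@H](O[Si](C)(C)C(C)(C)C)[C@@H]2[C@@]1(CCC[C@@](C)(CO[Si](CC)(CC)CC)[C@H]1CO[Si](C)(C)C(C)(C)C)COC3=O` | intermediate |
| 19 | C19 alcohol | `C=C1C(=O)[C@]23C[C@H]1C[C@@H](O[Si](C)(C)C(C)(C)C)[C@@H]2[C@@]1(CCC[C@@](C)(CO)[C@H]1CO[Si](C)(C)C(C)(C)C)COC3=O` | intermediate |
| 20 | C19 acetate | `C=C1C(=O)[C@]23C[C@H]1C[C@@H](O[Si](C)(C)C(C)(C)C)[C@@H]2[C@@]1(CCC[C@@](C)(COC(C)=O)[C@H]1CO[Si](C)(C)C(C)(C)C)COC3=O` | intermediate |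
| 21 | 6,11-diol | `C=C1C(=O)[C@]23C[C@H]1C[C@@H](O)[C@@H]2[C@@]1(CCC[C@@](C)(COC(C)=O)[C@H]1CO)COC3=O` | intermediate |
| 22 | target | `C=C1C(=O)[C@]23C[C@H]1C[C@@H](O)[C@@H]2[C@@]1(CCC[C@@](C)(COC(C)=O)[C@H]1C=O)COC3=O` | target |

---

**Step count:** 20 steps in total, with a longest linear sequence of 14 steps (Steps 1–6 to fragment A, then Steps 13–20).

**Three steps most likely to fail**
1. **Step 13 (Ti(III) Giese coupling).** Intermolecular addition of a tertiary radical to a trisubstituted enoate must form vicinal quaternary/tertiary centres. Fallback: make the C9–C10 bond by 6-endo radical cyclization (Bu3SnH/AIBN) of the ester-tethered tertiary bromo-ester made from bromohydrin opening of **7** and esterification with the acid from **14**.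
2. **Step 14 (Pd-mediated ketene-acetal cyclization).** The complex substrate may give only protodesilylation or β-H elimination at the wrong site. Fallback: convert the isopropenyl methyl to an allylic chloride and close the C8–C15 bond by KHMDS intramolecular allylic alkylation of the lactone enolate.
3. **Step 2 (C5 hydroxymethylation stereocontrol).** The cis epimer needed (CH2OH cis to vinyl) may be only a minor product at equilibrium. Fallback: set C4 and C5 together by Rh-catalysed desymmetrizing vinylation of 4-methyl-4-(silyloxymethyl)cyclohexa-2,5-dienone, with vinyl as C6 and later ozonolysis to the aldehyde.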